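## The problem

The target joins three units: a trans-2-aryl-3-hydroxymethyl-2,3-dihydrobenzofuran, a guaiacyl ring on C2, and a 3,5,7-trihydroxychromen-4-one whose C2 is bonded to C4 of the dihydrobenzofuran. This biaryl-type bond sits next to the ring-fusion carbon C3a and is crowded by the C3 side chain. There are only two stereocentres, C2 (R) and C3 (S), adjacent and trans. C3 can steer C2 toward trans, but C2 is a para-oxygenated benzylic aryl ether carbon that ionises under acid, so both are best set together once and not disturbed again. The benzene ring of the dihydrobenzofuran is 1,2,3,4-tetrasubstituted (C3a alkyl, C4 aryl, C7 OH, C7a O1), a pattern that is awkward to reach by substitution of a bought arene. Six hydroxyl groups, among them a catechol-type phenol, the flavonol enol and a para-hydroxybenzyl ether, will not survive strong acid, base or oxidants once free, so they must be released together at the end under neutral conditions. The chromenone carries a 5-oxygen, which diverts alkaline peroxide cyclisation of chalcones to aurones, so the 3-hydroxyl needs its own selective oxidation. The two CH2O-level carbons on C3 and C4 are close enough to form a six-membered lactol or cyclic ether once C4 carries an aldehyde or enone, so they need different protecting groups. The enabling feature is that C7a and C7 bear O1 and OH as ortho neighbours and C7a is tied back to C3a through O1–C2–C3: a furan (future C3a, C4, C5, C6) and an ynol ether (future C7a, C7) linked through these atoms is the substrate of a gold-catalysed furan–yne phenol synthesis, which gives a 7-hydroxy-2,3-dihydrobenzofuran with the furan 3-substituent on C4.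

## Retrosynthesis

Target 29 is cut at five O–CH2Ph bonds to give flavonol 28. One protecting-group type on the guaiacyl oxygen, O7, the C3 hydroxymethyl oxygen and the two chromenone phenols means a single neutral final step; mixed silyl or acyl protection would add a step and expose the polyphenol to fluoride or base. The hydrogenolysis has to spare the benzylic C2–O1 bond and the chromenone double bond.

Flavonol 28 is cut at the C3–O bond to flavone 26, then at O1–C2 of the pyranone to chalcone 25, then at the Cα=Cβ bond to aldehyde 22 and acetophenone 24. The one-step alkaline peroxide route from 25 to 28 is set aside because the 6'-alkoxy group steers it to aurones. An acylation/1,3-diketone route is set aside because it needs the C4 acid, an α-oxygenated ketone and an acidic cyclodehydration that the benzylic ether at C2 may not tolerate. The cut removes the whole chromenone and leaves a dihydrobenzofuran with a one-carbon handle. It asks for a condensation on an ortho-substituted aldehyde and for an oxygen transfer that picks the enol-ether double bond of 26.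

Aldehyde 22 goes back through benzylic alcohol 21 and silyl ether 20 to phenol 19 (oxidation, desilylation, phenol benzylation). O7 is benzylated because a free para-phenoxide would switch off the aldehyde in the condensation. The C3 hydroxymethyl oxygen is already a benzyl ether and only the C4 carbon carries silicon, so the C4 alcohol can be freed and oxidised alone and no lactol, lactone or oxa-Michael ring can form.

Phenol 19 is cut at C3a–C7a and C6–C7, with the C7 oxygen traced back to a furan oxygen, to give the acyclic furyl ynol ether 17. The arene appears with all four substituents in place. The neighbouring options close O1–C2 onto a preformed arene and would first need a 1,2,3,4-tetrasubstituted benzene made with regiocontrol. Precursor 17 has no ring beyond the furan, and its two stereocentres are spectators. The forward step must activate the alkyne faster than the benzylic C–O bond of the ynol ether ionises.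

Ynol ether 17 is cut at the O–C(sp) bond to secondary alcohol 14; the two alkyne carbons come through dichlorovinyl ether 15 and lithium alkynyl ether 16. The carbinol C–O bond is carried unchanged into O1–C2, so the configuration of 14 is that of the ring.

Alcohol 14 goes back by primary O-benzylation to diol 12, by reductive removal of the auxiliary to aldol adduct 11, and by cutting the bond between the carbinol carbon and the furyl-bearing carbon to imide 8 and aldehyde 9. An auxiliary-controlled syn aldol sets both centres in one step with a known sense. Because O1–C2 is formed with retention, the syn adduct maps onto the trans ring; an anti aldol would give the cis ring. Benzyl is chosen over silyl for the primary oxygen because a silyl group could migrate to the neighbouring alkoxide when the ynol ether is made.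

Imide 8 is cut at the N–acyl bond to acid 5 and oxazolidinone 6. Acid 5 goes back by oxidation to alcohol 4, by cutting the furan C2–CH2 bond to silyl ether 2 (through 2-lithiofuran 3), and by desilylation to 3-furanmethanol 1. The furan thus brings the future C3a–C6 and the C4 carbon handle from a commercial C5 unit.

Acetophenone 24 comes from 2,4,6-trihydroxyacetophenone 23 by benzylation of the two phenols that are not hydrogen-bonded to the ketone, so ring A of the chromenone is bought, not built.

## Roads not taken

Alternative 1: The dihydrobenzofuran is cut at C3–C3a and traced to a flavanone. In the forward step PhI(OAc)2 and H2SO4 in trimethyl orthoformate–methanol convert (2R)-flavanone A1 into the trans ester A2 by an oxidative 1,2-shift of the fused aryl carbon from the carbonyl carbon to C3, with contraction of the pyranone.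
- Merits: the arene is bought, C2 controls C3 (trans), the ester is the hydroxymethyl precursor and the bromine marks C4.
- Weak points: all stereochemical information rests on one centre in A1, which can racemise by reversible ring opening to the chalcone in the strongly acidic medium. A1 itself needs an asymmetric synthesis. The guaiacyl ring must be deactivated as a tosylate against the oxidant. After A2 there remain ester reduction, tosylate exchange and conversion of a hindered aryl bromide into a carbon substituent before the flavonol can be started.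
- Comparison: its intermediates are bench-stable and its key step is operationally simple, which the labile ynol ether 17 cannot match. Against this the chosen plan sets an aldol that fixes both centres with a predictable sense, no racemisable intermediate, and a C4 carbon that is present from the first step.

Alternative 2: The cut lies in ring A of the chromenone (C4a–C5). In the forward step Mg(OMe)2 in methanol opens 4-hydroxy-2-pyranone A3 to a chelated tetraketo ester that folds by Claisen condensation into the phloroglucinol ring of diketone A4, which would cyclodehydrate to the 5,7-dihydroxyflavone.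
- Merits: biomimetic, no benzyl groups on ring A, no chalcone and no hot iodine step.
- Weak points: it builds a ring that is commercial in 23. A3 must be assembled on a hindered aryl ketone that already contains the complete dihydrobenzofuran, so the hard part of the target is untouched. The folding can go by aldol instead of Claisen. The free phenols of the product complicate the 3-hydroxylation that is still needed.
- Comparison: it is better in protecting-group economy on ring A. The chosen plan sets against this the convergent use of 24 and a key step spent on the ring that cannot be bought.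

Alternative 3: The cut is at O1–C2 and C3–OH of the flavonol. KOH in ethanol converts aurone dibromide A5 into flavonol A6, which is identical with 28; hydroxide opens the five-membered ring at the brominated ketal carbon and the phenoxide displaces the benzylic bromide.
- Merits: one step makes the pyranone and the 3-hydroxyl, it uses the aurone manifold that 6'-alkoxychalcones prefer, and it needs no dioxirane. In the way the C3 oxygen is introduced it is as good as or better than the chosen end game, and it could be grafted onto aldehyde 22 in the same number of steps.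
- Weak points: elemental bromine must add to the aurone double bond in the presence of four electron-rich rings and several benzylic positions, and base can return the aurone by elimination.
- Comparison: the chosen end game sets against it catalytic iodine and a neutral oxygen-transfer reagent, neither of which halogenates the arenes, and a ketone partner (24) that is one step from a commercial compound.

Key step: step 9

Remark: (2R,3S) is the trans isomer (aryl on C2 and CH2OH on C3 on opposite faces); O-benzylvanillin 9 is taken as the commercial form of vanillin.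

## Steps

Step 1
Reactants: 1 3-furanmethanol
Product: 2 tert-butyl(furan-3-ylmethoxy)dimethylsilane
Conditions: TBSCl, imidazole, DMF, rt
Reagents that add atoms: tert-butyldimethylsilyl chloride, CC(C)(C)[Si](C)(C)Cl
Why: Standard silylation of a primary alcohol; the silyl ether carries the future C4 carbon through the organometallic and gold steps and is later the only fluoride-labile group.

Step 2
Reactants: 2 tert-butyl(furan-3-ylmethoxy)dimethylsilane
Product: 4 2-[3-(tert-butyldimethylsilyloxymethyl)furan-2-yl]ethanol, via 2-lithiofuran 3 (not isolated)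
Conditions: n-BuLi, THF, −78 → −20 °C; ethylene oxide, BF3·OEt2, −78 °C
Reagents that add atoms: ethylene oxide, C1CO1
Why: Directed α-lithiation of a 3-(oxymethyl)furan at C2, the α-position beside the coordinating side chain, followed by Lewis-acid-assisted epoxide opening; keeping the anion cold and free of polar additives should outrun 1,4 migration of silicon from oxygen to carbon.

Step 3
Reactants: 4 2-[3-(tert-butyldimethylsilyloxymethyl)furan-2-yl]ethanol
Product: 5 2-[3-(tert-butyldimethylsilyloxymethyl)furan-2-yl]acetic acid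
Conditions: TEMPO (cat.), PhI(OAc)2, MeCN–pH 7 buffer, 0 °C → rt
Reagents that add atoms: water, O
Why: Nitroxyl-catalysed oxidation of a primary alcohol to the acid through the aldehyde hydrate; the buffered, near-neutral medium should leave the silyl ether and the furan intact.

Step 4
Reactants: 5 2-[3-(tert-butyldimethylsilyloxymethyl)furan-2-yl]acetic acid; 6 (R)-4-benzyl-2-oxazolidinone
Product: 8 (4R)-4-benzyl-3-{2-[3-(tert-butyldimethylsilyloxymethyl)furan-2-yl]acetyl}oxazolidin-2-one, via mixed pivalic anhydride 7 (not isolated)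
Conditions: PivCl, Et3N, THF, −20 °C; then 6, LiCl, −20 °C → rt
Reagents that add atoms: none
Why: N-Acylation of the oxazolidinone through the mixed anhydride under LiCl/amine activation, which avoids strong base at the acidic furylacetyl position.

Step 5
Reactants: 8 (4R)-4-benzyl-3-{2-[3-(tert-butyldimethylsilyloxymethyl)furan-2-yl]acetyl}oxazolidin-2-one; 9 4-benzyloxy-3-methoxybenzaldehyde
Product: 11 (4R)-4-benzyl-3-[(2S,3R)-3-(4-benzyloxy-3-methoxyphenyl)-2-[3-(tert-butyldimethylsilyloxymethyl)furan-2-yl]-3-hydroxypropanoyl]oxazolidin-2-one, via boron Z-enolate 10 (not isolated)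
Conditions: Bu2BOTf, i-Pr2NEt, CH2Cl2, −78 → 0 °C; 9, −78 → 0 °C; pH 7 buffer, MeOH, H2O2, 0 °C
Reagents that add atoms: none
Why: Evans syn aldol: the Z-boron enolate reacts through a chair Zimmerman–Traxler transition state on the enolate face away from the benzyl group of the dipole-opposed (R)-auxiliary, which should set (2S,3R). These are both ring stereocentres, in the syn relation that becomes trans once O1–C2 is carried into the ring with retention.

Step 6
Reactants: 11 (4R)-4-benzyl-3-[(2S,3R)-3-(4-benzyloxy-3-methoxyphenyl)-2-[3-(tert-butyldimethylsilyloxymethyl)furan-2-yl]-3-hydroxypropanoyl]oxazolidin-2-one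
Product: 12 (1R,2S)-1-(4-benzyloxy-3-methoxyphenyl)-2-[3-(tert-butyldimethylsilyloxymethyl)furan-2-yl]propane-1,3-diol
Conditions: LiBH4, MeOH (1 equiv), THF, 0 °C
Reagents that add atoms: none
Why: Reductive cleavage of the N-acyl oxazolidinone at the exocyclic carbonyl gives the primary alcohol and returns the auxiliary; a short reaction at 0 °C limits retro-aldol, and neither stereocentre is touched.

Step 7
Reactants: 12 (1R,2S)-1-(4-benzyloxy-3-methoxyphenyl)-2-[3-(tert-butyldimethylsilyloxymethyl)furan-2-yl]propane-1,3-diol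
Product: 14 (1R,2S)-3-benzyloxy-1-(4-benzyloxy-3-methoxyphenyl)-2-[3-(tert-butyldimethylsilyloxymethyl)furan-2-yl]propan-1-ol, via stannylene acetal 13 (not isolated)
Conditions: Bu2SnO, toluene, reflux (−H2O); BnBr, Bu4NI, toluene, 90 °C; aq. KF
Reagents that add atoms: benzyl bromide, BrCc1ccccc1
Why: Stannylene-acetal-mediated monoalkylation of a 1,3-diol goes to the primary oxygen and leaves the secondary benzylic hydroxyl free; the fluoride-free alkylation spares the silyl ether, and a benzyl ether cannot migrate to the alkoxide of step 8.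

Step 8
Reactants: 14 (1R,2S)-3-benzyloxy-1-(4-benzyloxy-3-methoxyphenyl)-2-[3-(tert-butyldimethylsilyloxymethyl)furan-2-yl]propan-1-ol
Product: 17 (1R,2S)-3-benzyloxy-1-(4-benzyloxy-3-methoxyphenyl)-1-ethynyloxy-2-[3-(tert-butyldimethylsilyloxymethyl)furan-2-yl]propane, via dichlorovinyl ether 15 (not isolated), via lithium alkynyl ether 16 (not isolated)
Conditions: KH, THF, 0 °C; Cl2C=CHCl, −50 °C → rt; n-BuLi (2.5 equiv), −78 → −40 °C; MeOH, −78 °C
Reagents that add atoms: trichloroethylene, ClC=C(Cl)Cl
Why: Addition of the potassium alkoxide to dichloroacetylene formed in situ gives the (E)-1,2-dichlorovinyl ether; elimination and chlorine–lithium exchange with n-BuLi followed by protonation give the terminal ynol ether, a sequence established for secondary and benzylic alcohols. The carbinol C–O bond is not broken, so the configuration is retained.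

Step 9
Reactants: 17 (1R,2S)-3-benzyloxy-1-(4-benzyloxy-3-methoxyphenyl)-1-ethynyloxy-2-[3-(tert-butyldimethylsilyloxymethyl)furan-2-yl]propane
Product: 19 (2R,3S)-3-(benzyloxymethyl)-2-(4-benzyloxy-3-methoxyphenyl)-4-(tert-butyldimethylsilyloxymethyl)-2,3-dihydrobenzofuran-7-ol, via arene oxide 18 (not isolated)
Conditions: (Ph3P)AuNTf2 (3 mol %), CH2Cl2, 4 Å MS, −20 → 0 °C
Reagents that add atoms: none
Why: Cationic monovalent gold binds the ynol ether, which the oxygen polarises so that the oxygen-bearing alkyne carbon is the electrophile; furan C2 attacks it in a 5-exo-dig closure that forms C3a–C7a and the dihydrofuran ring and leaves a cyclopropyl gold carbenoid. Opening of the furan gives a dienal–gold carbene whose carbonyl oxygen adds to the carbene carbon to give an oxepine, and 6π-electrocyclisation of this oxepine to arene oxide 18 forms C6–C7 and closes the benzene ring. The epoxide opens at C6–O because the resulting cyclohexadienyl cation places charge on C7a, where O1 stabilises it, and proton loss from C7 gives the phenol. The closest known reaction type is the gold-catalysed furan–yne phenol synthesis in its alkynyl ether and ynamide variants, which give 7-hydroxy-2,3-dihydrobenzofurans and 7-hydroxyindolines. No stereocentre is formed; C2 and C3 come from the aldol of step 5 and have no pathway for epimerisation in a neutral, non-ionising medium. The step needs regioselectivity (hydroxyl on C7, silyloxymethyl on C4), which the ynol ether polarisation and the position of the furan 3-substituent secure, and chemoselectivity for π-activation over heterolysis of the benzylic C2–O1 bond, which the fast intramolecular five-ring closure, the low temperature and the non-acidic catalyst are meant to secure.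

Step 10
Reactants: 19 (2R,3S)-3-(benzyloxymethyl)-2-(4-benzyloxy-3-methoxyphenyl)-4-(tert-butyldimethylsilyloxymethyl)-2,3-dihydrobenzofuran-7-ol
Product: 20 (2R,3S)-7-benzyloxy-3-(benzyloxymethyl)-2-(4-benzyloxy-3-methoxyphenyl)-4-(tert-butyldimethylsilyloxymethyl)-2,3-dihydrobenzofuran
Conditions: BnBr, K2CO3, DMF, rt
Reagents that add atoms: benzyl bromide, BrCc1ccccc1
Why: Williamson etherification of the phenol; masking O7, which is para to C4, keeps a phenoxide from deactivating the aldehyde in step 14 and protects the ring from the later oxidants.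

Step 11
Reactants: 20 (2R,3S)-7-benzyloxy-3-(benzyloxymethyl)-2-(4-benzyloxy-3-methoxyphenyl)-4-(tert-butyldimethylsilyloxymethyl)-2,3-dihydrobenzofuran
Product: 21 [(2R,3S)-7-benzyloxy-3-(benzyloxymethyl)-2-(4-benzyloxy-3-methoxyphenyl)-2,3-dihydrobenzofuran-4-yl]methanol
Conditions: Bu4NF, THF, 0 °C → rt
Reagents that add atoms: none
Why: Fluoride cleavage of the only silyl ether; the benzyl ethers and the ring are inert.

Step 12
Reactants: 21 [(2R,3S)-7-benzyloxy-3-(benzyloxymethyl)-2-(4-benzyloxy-3-methoxyphenyl)-2,3-dihydrobenzofuran-4-yl]methanol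
Product: 22 (2R,3S)-7-benzyloxy-3-(benzyloxymethyl)-2-(4-benzyloxy-3-methoxyphenyl)-2,3-dihydrobenzofuran-4-carbaldehyde
Conditions: MnO2, CH2Cl2, rt
Reagents that add atoms: none
Why: Selective heterogeneous oxidation of a benzylic alcohol to the aldehyde; with the C3 oxygen benzylated no lactol can form and over-oxidation is not expected.

Step 13
Reactants: 23 2,4,6-trihydroxyacetophenone
Product: 24 1-[2,4-bis(benzyloxy)-6-hydroxyphenyl]ethanone
Conditions: BnBr (2 equiv), K2CO3, DMF, rt
Reagents that add atoms: benzyl bromide, BrCc1ccccc1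
Why: Williamson etherification; the phenol hydrogen-bonded to the ketone is the least nucleophilic, so two equivalents of benzyl bromide take the other two oxygens.

Step 14
Reactants: 22 (2R,3S)-7-benzyloxy-3-(benzyloxymethyl)-2-(4-benzyloxy-3-methoxyphenyl)-2,3-dihydrobenzofuran-4-carbaldehyde; 24 1-[2,4-bis(benzyloxy)-6-hydroxyphenyl]ethanone
Product: 25 (E)-1-[2,4-bis(benzyloxy)-6-hydroxyphenyl]-3-[(2R,3S)-7-benzyloxy-3-(benzyloxymethyl)-2-(4-benzyloxy-3-methoxyphenyl)-2,3-dihydrobenzofuran-4-yl]prop-2-en-1-one
Conditions: KOH, EtOH–THF, rt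
Reagents that add atoms: none
Why: Claisen–Schmidt condensation of a non-enolisable aldehyde with the methyl ketone gives the E-chalcone; C3–H is not acidic enough to epimerise, and any flavanone formed by reversible oxa-Michael addition is carried into step 15.

Step 15
Reactants: 25 (E)-1-[2,4-bis(benzyloxy)-6-hydroxyphenyl]-3-[(2R,3S)-7-benzyloxy-3-(benzyloxymethyl)-2-(4-benzyloxy-3-methoxyphenyl)-2,3-dihydrobenzofuran-4-yl]prop-2-en-1-one
Product: 26 5,7-bis(benzyloxy)-2-[(2R,3S)-7-benzyloxy-3-(benzyloxymethyl)-2-(4-benzyloxy-3-methoxyphenyl)-2,3-dihydrobenzofuran-4-yl]-4H-chromen-4-one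
Conditions: I2 (cat.), DMSO, 120 °C
Reagents that add atoms: none
Why: Iodine-mediated oxidative cyclisation of a 2'-hydroxychalcone (oxa-Michael closure, α-iodination, elimination) with DMSO as terminal oxidant; this six-ring closure is not diverted to the aurone by the 6'-alkoxy group.

Step 16
Reactants: 26 5,7-bis(benzyloxy)-2-[(2R,3S)-7-benzyloxy-3-(benzyloxymethyl)-2-(4-benzyloxy-3-methoxyphenyl)-2,3-dihydrobenzofuran-4-yl]-4H-chromen-4-one
Product: 28 5,7-bis(benzyloxy)-2-[(2R,3S)-7-benzyloxy-3-(benzyloxymethyl)-2-(4-benzyloxy-3-methoxyphenyl)-2,3-dihydrobenzofuran-4-yl]-3-hydroxy-4H-chromen-4-one, via flavone epoxide 27 (not isolated)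
Conditions: DMDO, acetone–CH2Cl2, 0 °C → rt; then p-TsOH (cat.), CH2Cl2, rt
Reagents that add atoms: dimethyldioxirane, CC1(C)OO1
Why: Dioxirane epoxidation of the enol-ether double bond of the flavone and acid-catalysed opening of the 2,3-epoxide with tautomerisation give the 3-hydroxyflavone, a sequence known for 5,7-dibenzyloxyflavones.

Step 17
Reactants: 28 5,7-bis(benzyloxy)-2-[(2R,3S)-7-benzyloxy-3-(benzyloxymethyl)-2-(4-benzyloxy-3-methoxyphenyl)-2,3-dihydrobenzofuran-4-yl]-3-hydroxy-4H-chromen-4-one
Product: 29 3,5,7-trihydroxy-2-[(2R,3S)-7-hydroxy-2-(4-hydroxy-3-methoxyphenyl)-3-(hydroxymethyl)-2,3-dihydrobenzofuran-4-yl]-4H-chromen-4-one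
Conditions: H2 (1 atm), Pd/C, THF–MeOH, rt
Reagents that add atoms: none
Why: Catalytic hydrogenolysis of five benzyl ethers under neutral conditions; benzyl ethers should cleave faster than the cyclic benzylic C2–O1 ether, and the chromenone double bond is not normally reduced under these conditions.

## Compound list

1 | 3-furanmethanol | OCc1ccoc1 | starting material
2 | tert-butyl(furan-3-ylmethoxy)dimethylsilane | CC(C)(C)[Si](C)(C)OCc1ccoc1 | intermediate
3 | [3-(tert-butyldimethylsilyloxymethyl)furan-2-yl]lithium | [Li]c1occc1CO[Si](C)(C)C(C)(C)C | intermediate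
4 | 2-[3-(tert-butyldimethylsilyloxymethyl)furan-2-yl]ethanol | OCCc1occc1CO[Si](C)(C)C(C)(C)C | intermediate
5 | 2-[3-(tert-butyldimethylsilyloxymethyl)furan-2-yl]acetic acid | OC(=O)Cc1occc1CO[Si](C)(C)C(C)(C)C | intermediate
6 | (R)-4-benzyl-2-oxazolidinone | O=C1N[C@H](Cc2ccccc2)CO1 | starting material
7 | 2-[3-(tert-butyldimethylsilyloxymethyl)furan-2-yl]acetic pivalic anhydride | CC(C)(C)C(=O)OC(=O)Cc1occc1CO[Si](C)(C)C(C)(C)C | intermediate
8 | (4R)-4-benzyl-3-{2-[3-(tert-butyldimethylsilyloxymethyl)furan-2-yl]acetyl}oxazolidin-2-one | O=C1N(C(=O)Cc2occc2CO[Si](C)(C)C(C)(C)C)[C@H](Cc2ccccc2)CO1 | intermediate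
9 | 4-benzyloxy-3-methoxybenzaldehyde | COc1cc(C=O)ccc1OCc1ccccc1 | starting material
10 | (Z)-dibutylboron enolate of imide 8 | CCCCB(CCCC)O/C(=C\c1occc1CO[Si](C)(C)C(C)(C)C)N1C(=O)OC[C@H]1Cc1ccccc1 | intermediate
11 | (4R)-4-benzyl-3-[(2S,3R)-3-(4-benzyloxy-3-methoxyphenyl)-2-[3-(tert-butyldimethylsilyloxymethyl)furan-2-yl]-3-hydroxypropanoyl]oxazolidin-2-one | COc1cc([C@H](O)[C@H](C(=O)N2C(=O)OC[C@H]2Cc2ccccc2)c2occc2CO[Si](C)(C)C(C)(C)C)ccc1OCc1ccccc1 | intermediate
12 | (1R,2S)-1-(4-benzyloxy-3-methoxyphenyl)-2-[3-(tert-butyldimethylsilyloxymethyl)furan-2-yl]propane-1,3-diol | COc1cc([C@H](O)[C@H](CO)c2occc2CO[Si](C)(C)C(C)(C)C)ccc1OCc1ccccc1 | intermediate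
13 | 2,2-dibutyl-1,3,2-dioxastanninane (stannylene acetal) of diol 12, stereocentres as in 12 | COc1cc([C@@H]2O[Sn](CCCC)(CCCC)OC[C@@H]2c2occc2CO[Si](C)(C)C(C)(C)C)ccc1OCc1ccccc1 | intermediate
14 | (1R,2S)-3-benzyloxy-1-(4-benzyloxy-3-methoxyphenyl)-2-[3-(tert-butyldimethylsilyloxymethyl)furan-2-yl]propan-1-ol | COc1cc([C@H](O)[C@H](COCc2ccccc2)c2occc2CO[Si](C)(C)C(C)(C)C)ccc1OCc1ccccc1 | intermediate
15 | (1R,2S)-3-benzyloxy-1-(4-benzyloxy-3-methoxyphenyl)-1-[(E)-1,2-dichlorovinyloxy]-2-[3-(tert-butyldimethylsilyloxymethyl)furan-2-yl]propane | COc1cc([C@H](O/C(Cl)=C\Cl)[C@H](COCc2ccccc2)c2occc2CO[Si](C)(C)C(C)(C)C)ccc1OCc1ccccc1 | intermediate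
16 | lithium acetylide of ynol ether 17 | COc1cc([C@H](OC#C[Li])[C@H](COCc2ccccc2)c2occc2CO[Si](C)(C)C(C)(C)C)ccc1OCc1ccccc1 | intermediate
17 | (1R,2S)-3-benzyloxy-1-(4-benzyloxy-3-methoxyphenyl)-1-ethynyloxy-2-[3-(tert-butyldimethylsilyloxymethyl)furan-2-yl]propane | COc1cc([C@H](OC#C)[C@H](COCc2ccccc2)c2occc2CO[Si](C)(C)C(C)(C)C)ccc1OCc1ccccc1 | intermediate
18 | (2R,3S)-3-(benzyloxymethyl)-2-(4-benzyloxy-3-methoxyphenyl)-4-(tert-butyldimethylsilyloxymethyl)-6,7-epoxy-2,3,6,7-tetrahydrobenzofuran (arene oxide, epoxide configuration undefined) | COc1cc([C@@H]2OC3=C([C@H]2COCc2ccccc2)C(CO[Si](C)(C)C(C)(C)C)=CC4OC34)ccc1OCc1ccccc1 | intermediate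
19 | (2R,3S)-3-(benzyloxymethyl)-2-(4-benzyloxy-3-methoxyphenyl)-4-(tert-butyldimethylsilyloxymethyl)-2,3-dihydrobenzofuran-7-ol | COc1cc([C@@H]2Oc3c(O)ccc(CO[Si](C)(C)C(C)(C)C)c3[C@H]2COCc2ccccc2)ccc1OCc1ccccc1 | intermediate
20 | (2R,3S)-7-benzyloxy-3-(benzyloxymethyl)-2-(4-benzyloxy-3-methoxyphenyl)-4-(tert-butyldimethylsilyloxymethyl)-2,3-dihydrobenzofuran | COc1cc([C@@H]2Oc3c(OCc4ccccc4)ccc(CO[Si](C)(C)C(C)(C)C)c3[C@H]2COCc2ccccc2)ccc1OCc1ccccc1 | intermediate
21 | [(2R,3S)-7-benzyloxy-3-(benzyloxymethyl)-2-(4-benzyloxy-3-methoxyphenyl)-2,3-dihydrobenzofuran-4-yl]methanol | COc1cc([C@@H]2Oc3c(OCc4ccccc4)ccc(CO)c3[C@H]2COCc2ccccc2)ccc1OCc1ccccc1 | intermediate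
22 | (2R,3S)-7-benzyloxy-3-(benzyloxymethyl)-2-(4-benzyloxy-3-methoxyphenyl)-2,3-dihydrobenzofuran-4-carbaldehyde | COc1cc([C@@H]2Oc3c(OCc4ccccc4)ccc(C=O)c3[C@H]2COCc2ccccc2)ccc1OCc1ccccc1 | intermediate
23 | 2,4,6-trihydroxyacetophenone | CC(=O)c1c(O)cc(O)cc1O | starting material
24 | 1-[2,4-bis(benzyloxy)-6-hydroxyphenyl]ethanone | CC(=O)c1c(O)cc(OCc2ccccc2)cc1OCc1ccccc1 | intermediate
25 | (E)-1-[2,4-bis(benzyloxy)-6-hydroxyphenyl]-3-[(2R,3S)-7-benzyloxy-3-(benzyloxymethyl)-2-(4-benzyloxy-3-methoxyphenyl)-2,3-dihydrobenzofuran-4-yl]prop-2-en-1-one | COc1cc([C@@H]2Oc3c(OCc4ccccc4)ccc(/C=C/C(=O)c4c(O)cc(OCc5ccccc5)cc4OCc4ccccc4)c3[C@H]2COCc2ccccc2)ccc1OCc1ccccc1 | intermediate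
26 | 5,7-bis(benzyloxy)-2-[(2R,3S)-7-benzyloxy-3-(benzyloxymethyl)-2-(4-benzyloxy-3-methoxyphenyl)-2,3-dihydrobenzofuran-4-yl]-4H-chromen-4-one | COc1cc([C@@H]2Oc3c(OCc4ccccc4)ccc(-c4cc(=O)c5c(OCc6ccccc6)cc(OCc6ccccc6)cc5o4)c3[C@H]2COCc2ccccc2)ccc1OCc1ccccc1 | intermediate
27 | 5,7-bis(benzyloxy)-2-[(2R,3S)-7-benzyloxy-3-(benzyloxymethyl)-2-(4-benzyloxy-3-methoxyphenyl)-2,3-dihydrobenzofuran-4-yl]-2,3-epoxychroman-4-one (epoxide configuration undefined) | COc1cc([C@@H]2Oc3c(OCc4ccccc4)ccc(C45Oc6cc(OCc7ccccc7)cc(OCc7ccccc7)c6C(=O)C4O5)c3[C@H]2COCc2ccccc2)ccc1OCc1ccccc1 | intermediate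
28 | 5,7-bis(benzyloxy)-2-[(2R,3S)-7-benzyloxy-3-(benzyloxymethyl)-2-(4-benzyloxy-3-methoxyphenyl)-2,3-dihydrobenzofuran-4-yl]-3-hydroxy-4H-chromen-4-one | COc1cc([C@@H]2Oc3c(OCc4ccccc4)ccc(-c4oc5cc(OCc6ccccc6)cc(OCc6ccccc6)c5c(=O)c4O)c3[C@H]2COCc2ccccc2)ccc1OCc1ccccc1 | intermediate
29 | 3,5,7-trihydroxy-2-[(2R,3S)-7-hydroxy-2-(4-hydroxy-3-methoxyphenyl)-3-(hydroxymethyl)-2,3-dihydrobenzofuran-4-yl]-4H-chromen-4-one | COc1cc([C@@H]2Oc3c(O)ccc(-c4oc5cc(O)cc(O)c5c(=O)c4O)c3[C@H]2CO)ccc1O | target

## Step count and least certain steps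

Total: 17 steps. Longest linear sequence: 16 steps (1 to 29 through steps 1–12 and 14–17); step 13 is a one-step branch.

Step 9 (key step). Most likely failure: heterolysis of the benzylic C2–O1 bond once gold has turned the ynol ether into a ketene-oxonium, because the para-benzyloxy group stabilises the benzylic cation; this would lead to fragmentation or a 1,3-shift of the benzylic group instead of cyclisation. Hydration of the ynol ether by traces of water and addition of the product phenol to unreacted ynol ether are lesser losses.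

Fallback: carry the para-oxygen through the gold step as a chloride, which cannot support the cation, and install the oxygen afterwards. The fallback sets out from imide 8 and returns at 20.
- The aldol of step 5 would be run with commercial 4-chloro-3-methoxybenzaldehyde to give the syn adduct F1.
- LiBH4 would give the diol F2; its stannylene acetal F3 would be benzylated to the primary benzyl ether F4.
- The sequence of step 8 would pass through the dichlorovinyl ether F5 and the lithium alkynyl ether F6 to the chloroaryl ynol ether F7.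
- The gold step would then give, through the arene oxide F8, the chloroaryl phenol F9.
- Miyaura borylation (B2pin2, Pd2(dba)3, XPhos, KOAc, dioxane, 100 °C) would give the aryl boronate F10.
- Oxidation (NaBO3, THF–H2O) would give the bisphenol F11, and benzylation of both phenols (BnBr, K2CO3, DMF) returns to 20.

Step 8. Most likely failure: loss of the terminal ynol ether during isolation, by hydration on silica or by sigmatropic shift of the electron-rich benzylic group on warming; base-induced elimination across the benzylic ether during the n-BuLi stage is a second risk. Fallback, from 16 back to 17: quench the lithium alkynyl ether with Me3SiCl at −78 °C to give the C-silyl ynol ether F12, which can be purified and stored, and release 17 with K2CO3 in MeOH at 0 °C directly before step 9.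

Step 2. Most likely failure: migration of the silyl group from oxygen to the lithiated carbon, or partial lithiation at C5, before the epoxide is opened. Fallback, from 2 back to 5 (it replaces steps 2 and 3):
- Electrophilic bromination (NBS, DMF, −20 °C) at the α-position next to the side chain gives the 2-bromofuran F13.
- Negishi coupling with the Reformatsky reagent BrZnCH2CO2Et (Pd2(dba)3, XPhos, THF, 50 °C) gives the ethyl furylacetate F14.
- Saponification (LiOH, THF–H2O) gives acid 5.

Step 16. Most likely failure: slow epoxidation of the twisted, hindered flavone, so that oxidation of the electron-rich rings or of benzylic C–H bonds competes. Fallback, from 26 back to 28: deprotonation at C3 with LDA (THF, −78 °C), trapping with B(OMe)3 to the flavone-3-boronate F15, and oxidation with H2O2–AcOH, which uses no electrophilic oxidant on the arenes.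

Step 17. Most likely failure: hydrogenolytic opening of the benzylic C2–O1 bond, or incomplete removal of the aliphatic benzyl ether. Fallback, from 28 to 29: Lewis-acid debenzylation with BCl3 and pentamethylbenzene as cation scavenger (CH2Cl2, −78 °C), which removes benzyl groups without a metal surface and forms no new intermediate.

## Further compounds

F1 | step 9 | (4R)-4-benzyl-3-[(2S,3R)-3-(4-chloro-3-methoxyphenyl)-2-[3-(tert-butyldimethylsilyloxymethyl)furan-2-yl]-3-hydroxypropanoyl]oxazolidin-2-one | COc1cc([C@H](O)[C@H](C(=O)N2C(=O)OC[C@H]2Cc2ccccc2)c2occc2CO[Si](C)(C)C(C)(C)C)ccc1Cl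
F2 | step 9 | (1R,2S)-1-(4-chloro-3-methoxyphenyl)-2-[3-(tert-butyldimethylsilyloxymethyl)furan-2-yl]propane-1,3-diol | COc1cc([C@H](O)[C@H](CO)c2occc2CO[Si](C)(C)C(C)(C)C)ccc1Cl
F3 | step 9 | 2,2-dibutyl-1,3,2-dioxastanninane (stannylene acetal) of diol F2 | COc1cc([C@@H]2O[Sn](CCCC)(CCCC)OC[C@@H]2c2occc2CO[Si](C)(C)C(C)(C)C)ccc1Cl
F4 | step 9 | (1R,2S)-3-benzyloxy-1-(4-chloro-3-methoxyphenyl)-2-[3-(tert-butyldimethylsilyloxymethyl)furan-2-yl]propan-1-ol | COc1cc([C@H](O)[C@H](COCc2ccccc2)c2occc2CO[Si](C)(C)C(C)(C)C)ccc1Cl
F5 | step 9 | (1R,2S)-3-benzyloxy-1-(4-chloro-3-methoxyphenyl)-1-[(E)-1,2-dichlorovinyloxy]-2-[3-(tert-butyldimethylsilyloxymethyl)furan-2-yl]propane | COc1cc([C@H](O/C(Cl)=C\Cl)[C@H](COCc2ccccc2)c2occc2CO[Si](C)(C)C(C)(C)C)ccc1Cl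
F6 | step 9 | lithium acetylide of ynol ether F7 | COc1cc([C@H](OC#C[Li])[C@H](COCc2ccccc2)c2occc2CO[Si](C)(C)C(C)(C)C)ccc1Cl
F7 | step 9 | (1R,2S)-3-benzyloxy-1-(4-chloro-3-methoxyphenyl)-1-ethynyloxy-2-[3-(tert-butyldimethylsilyloxymethyl)furan-2-yl]propane | COc1cc([C@H](OC#C)[C@H](COCc2ccccc2)c2occc2CO[Si](C)(C)C(C)(C)C)ccc1Cl
F8 | step 9 | (2R,3S)-3-(benzyloxymethyl)-2-(4-chloro-3-methoxyphenyl)-4-(tert-butyldimethylsilyloxymethyl)-6,7-epoxy-2,3,6,7-tetrahydrobenzofuran | COc1cc([C@@H]2OC3=C([C@H]2COCc2ccccc2)C(CO[Si](C)(C)C(C)(C)C)=CC4OC34)ccc1Cl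
F9 | step 9 | (2R,3S)-3-(benzyloxymethyl)-2-(4-chloro-3-methoxyphenyl)-4-(tert-butyldimethylsilyloxymethyl)-2,3-dihydrobenzofuran-7-ol | COc1cc([C@@H]2Oc3c(O)ccc(CO[Si](C)(C)C(C)(C)C)c3[C@H]2COCc2ccccc2)ccc1Cl
F10 | step 9 | (2R,3S)-3-(benzyloxymethyl)-2-[3-methoxy-4-(4,4,5,5-tetramethyl-1,3,2-dioxaborolan-2-yl)phenyl]-4-(tert-butyldimethylsilyloxymethyl)-2,3-dihydrobenzofuran-7-ol | COc1cc([C@@H]2Oc3c(O)ccc(CO[Si](C)(C)C(C)(C)C)c3[C@H]2COCc2ccccc2)ccc1B1OC(C)(C)C(C)(C)O1
F11 | step 9 | (2R,3S)-3-(benzyloxymethyl)-2-(4-hydroxy-3-methoxyphenyl)-4-(tert-butyldimethylsilyloxymethyl)-2,3-dihydrobenzofuran-7-ol | COc1cc([C@@H]2Oc3c(O)ccc(CO[Si](C)(C)C(C)(C)C)c3[C@H]2COCc2ccccc2)ccc1O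
F12 | step 8 | (1R,2S)-3-benzyloxy-1-(4-benzyloxy-3-methoxyphenyl)-1-[(trimethylsilyl)ethynyloxy]-2-[3-(tert-butyldimethylsilyloxymethyl)furan-2-yl]propane | COc1cc([C@H](OC#C[Si](C)(C)C)[C@H](COCc2ccccc2)c2occc2CO[Si](C)(C)C(C)(C)C)ccc1OCc1ccccc1
F13 | step 2 | [(2-bromofuran-3-yl)methoxy](tert-butyl)dimethylsilane | Brc1occc1CO[Si](C)(C)C(C)(C)C
F14 | step 2 | ethyl 2-[3-(tert-butyldimethylsilyloxymethyl)furan-2-yl]acetate | CCOC(=O)Cc1occc1CO[Si](C)(C)C(C)(C)C
F15 | step 16 | dimethyl {5,7-bis(benzyloxy)-2-[(2R,3S)-7-benzyloxy-3-(benzyloxymethyl)-2-(4-benzyloxy-3-methoxyphenyl)-2,3-dihydrobenzofuran-4-yl]-4-oxo-4H-chromen-3-yl}boronate | COc1cc([C@@H]2Oc3c(OCc4ccccc4)ccc(-c4oc5cc(OCc6ccccc6)cc(OCc6ccccc6)c5c(=O)c4B(OC)OC)c3[C@H]2COCc2ccccc2)ccc1OCc1ccccc1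
F0 | step 17 | none | none
A1 | alternative 1 | (2R)-8-benzyloxy-5-bromo-2-(3-methoxy-4-tosyloxyphenyl)chroman-4-one | COc1cc([C@H]2CC(=O)c3c(Br)ccc(OCc4ccccc4)c3O2)ccc1OS(=O)(=O)c1ccc(C)cc1
A2 | alternative 1 | methyl (2R,3R)-7-benzyloxy-4-bromo-2-(3-methoxy-4-tosyloxyphenyl)-2,3-dihydrobenzofuran-3-carboxylate | COc1cc([C@@H]2Oc3c(OCc4ccccc4)ccc(Br)c3[C@H]2C(=O)OC)ccc1OS(=O)(=O)c1ccc(C)cc1
A3 | alternative 2 | 6-{4-[(2R,3S)-7-benzyloxy-3-(benzyloxymethyl)-2-(4-benzyloxy-3-methoxyphenyl)-2,3-dihydrobenzofuran-4-yl]-2,4-dioxobutyl}-4-hydroxy-2H-pyran-2-one | COc1cc([C@@H]2Oc3c(OCc4ccccc4)ccc(C(=O)CC(=O)Cc4cc(O)cc(=O)o4)c3[C@H]2COCc2ccccc2)ccc1OCc1ccccc1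
A4 | alternative 2 | 1-[(2R,3S)-7-benzyloxy-3-(benzyloxymethyl)-2-(4-benzyloxy-3-methoxyphenyl)-2,3-dihydrobenzofuran-4-yl]-3-(2,4,6-trihydroxyphenyl)propane-1,3-dione | COc1cc([C@@H]2Oc3c(OCc4ccccc4)ccc(C(=O)CC(=O)c4c(O)cc(O)cc4O)c3[C@H]2COCc2ccccc2)ccc1OCc1ccccc1
A5 | alternative 3 | 4,6-bis(benzyloxy)-2-bromo-2-{bromo[(2R,3S)-7-benzyloxy-3-(benzyloxymethyl)-2-(4-benzyloxy-3-methoxyphenyl)-2,3-dihydrobenzofuran-4-yl]methyl}benzofuran-3(2H)-one | COc1cc([C@@H]2Oc3c(OCc4ccccc4)ccc(C(Br)C4(Br)Oc5cc(OCc6ccccc6)cc(OCc6ccccc6)c5C4=O)c3[C@H]2COCc2ccccc2)ccc1OCc1ccccc1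
A6 | alternative 3 | 5,7-bis(benzyloxy)-2-[(2R,3S)-7-benzyloxy-3-(benzyloxymethyl)-2-(4-benzyloxy-3-methoxyphenyl)-2,3-dihydrobenzofuran-4-yl]-3-hydroxy-4H-chromen-4-one | COc1cc([C@@H]2Oc3c(OCc4ccccc4)ccc(-c4oc5cc(OCc6ccccc6)cc(OCc6ccccc6)c5c(=O)c4O)c3[C@H]2COCc2ccccc2)ccc1OCc1ccccc1
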